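**Retrosynthetic overview**
1. Target 26 comes from selective 6-O-angeloylation of diol 23. The (12E)-diene comes from a C9 but-2-ynyl chain (syn-hydrozirconation, vinylation), the 8α-carbinol from the 8(17)-alkene and 8-ketone, the 6α-OH from a 6α-CO2Me group (radical decarboxylative oxygenation), and C9–C11 from alkylation of a regiodefined enolate.
2. Key disconnection: C6–C7 and C5–C10 are opened together by a catalytic asymmetric intramolecular Diels–Alder reaction. Rings A and B form at the same moment from an achiral open chain, and no ring exists before this step.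
3. Enabling feature: ring B (C5–C10) holds oxygen at C8 and at C6 on either side of an unsubstituted C7H2. Writing C8–O as the enol silane C8(OSi)=C9 turns ring B into a cyclohexene, that is diene C7=C8–C9=C10 plus dienophile C5=C6. The four sp3 carbons C1–C4 of ring A are the tether, and the C4 gem-dimethyl group favours the folded chain.
4. C6 carries CO2Me as activator and catalyst handle, and this group is later exchanged for OH. The two axial methyl groups (C19, C20) steer the chemistry at C6, C8 and C9 to the α face or to the equatorial position.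
5. Triene 8 comes in three linear steps from 2,2-dimethylpent-4-enal (C1–C5, C18, C19), pentane-2,4-dione (C7–C10, C20) and trimethyl phosphonoacetate (C6 and the activator carbon).

Key step: step 5

Remark: labdane numbering (C1–C20) is used for all intermediates; α is the face opposite to the C10 methyl group.
Assumption: the (S)-configured oxazaborolidinium ion is taken to shield the enoate face that would lead to the mirror-image decalin; if the sense of induction were opposite, the mirror-image catalyst would be used with no other change.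

**Step 1**
Reactants: 1 2,2-dimethylpent-4-enal; 2 trimethyl phosphonoacetate
Product: 3 methyl (2E)-4,4-dimethylhepta-2,6-dienoate
Conditions: LiCl, DBU, MeCN, 0 °C to rt
Reagents that add atoms: none
Why: Horner–Wadsworth–Emmons olefination of a non-enolisable neopentyl aldehyde with a stabilised phosphonate should give the (E)-enoate, the quaternary carbon reinforcing the usual E preference; no stereocentre is formed.

**Step 2**
Reactants: 4 pentane-2,4-dione
Product: 5 (2E)-4-oxopent-2-en-2-yl trifluoromethanesulfonate
Conditions: Tf2O, aq Me4NOH, hexanes, 0–5 °C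
Reagents that add atoms: trifluoromethanesulfonic anhydride, O=S(=O)(OS(=O)(=O)C(F)(F)F)C(F)(F)F
Why: Biphasic O-triflation of a 1,3-dicarbonyl enolate with a non-chelating ammonium counter-ion, the known stereocomplementary enol triflate synthesis, should react through the open, dipole-minimised enolate and place the triflate trans to the acetyl group.

**Step 3**
Reactants: 3 methyl (2E)-4,4-dimethylhepta-2,6-dienoate; 5 (2E)-4-oxopent-2-en-2-yl trifluoromethanesulfonate
Product: 7 methyl (2E,8E)-4,4,8-trimethyl-10-oxoundeca-2,8-dienoate, via B-alkyl-9-BBN adduct 6 (not isolated)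
Conditions: 9-BBN-H, THF, 0 °C to rt; then 5, PdCl2(dppf) (5 mol %), aq K3PO4, DMF, rt
Reagents that add atoms: none
Why: Anti-Markovnikov hydroboration takes only the terminal alkene (the enoate is electron-poor and hindered), and the B-alkyl Suzuki–Miyaura coupling proceeds with retention at the enol triflate carbon, so the chain ends up trans to the acetyl group (8E).

**Step 4**
Reactants: 7 methyl (2E,8E)-4,4,8-trimethyl-10-oxoundeca-2,8-dienoate
Product: 8 methyl (2E,8E)-4,4,8-trimethyl-10-(triisopropylsilyloxy)undeca-2,8,10-trienoate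
Conditions: i-Pr3SiOTf, Et3N, CH2Cl2, −78 to 0 °C
Reagents that add atoms: triisopropylsilyl trifluoromethanesulfonate, CC(C)[Si](OS(=O)(=O)C(F)(F)F)(C(C)C)C(C)C
Why: Soft enolisation of the methyl ketone removes the kinetically most accessible proton at C7 and should give the cross-conjugated 2-silyloxydiene with the 8E geometry kept at low temperature; the enoate has no acidic proton.

**Step 5**
Reactants: 8 methyl (2E,8E)-4,4,8-trimethyl-10-(triisopropylsilyloxy)undeca-2,8,10-trienoate
Product: 9 methyl 4a,8,8-trimethyl-3-(triisopropylsilyloxy)-1,2,4a,5,6,7,8,8a-octahydronaphthalene-1-carboxylate (trans-fused; labdane numbering: C8=C9 enol silane; 5α-H; 10β-CH3; 6α-CO2Me)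
Conditions: (S)-3,3-diphenyl-1-(2-methylphenyl)tetrahydro-1H,3H-pyrrolo[1,2-c][1,3,2]oxazaborole (20 mol %), (CF3SO2)2NH (17 mol %), CH2Cl2 (0.01 M), −40 to −10 °C
Reagents that add atoms: none
Why: The oxazaborolidinium ion binds the ester carbonyl and lowers the LUMO of the C5=C6 enoate, which adds suprafacially to the s-cis C7=C8–C9=C10 silyloxydiene in a concerted, asynchronous [4+2] cycloaddition that forms C6–C7 and C5–C10 together. The closest known reaction type is the Lewis acid-catalysed type 1 intramolecular Diels–Alder reaction of terminally activated (E)-1,7,9-decatrienoates and -trienals, which has been run enantioselectively with the same cationic boron catalysts, and these catalysts are known to tolerate 2-(triisopropylsilyloxy)dienes. Ring B closes as the six-membered ring of the cycloaddition itself and ring A closes in the fused mode over the four-carbon tether C1–C4 through a chair-like fold, the bridged regioisomer being out of reach for so short a tether. The (E)-enoate geometry fixes H5 and H6 trans, the endo transition state (ester under the diene, tether outside) together with the 8E diene geometry (C1 outside, C20 inside) places H5 opposite to the C10 methyl group and so gives the trans-decalin with an equatorial 6α-ester, and the absolute sense comes from the catalyst, whose aryl group blocks one face of the bound enoate. The step needs endo over exo selectivity, catalyst turnover faster than any achiral background, and intra- over intermolecular reaction, and the ester-bound Lewis acid, the acid-stable triisopropylsilyl group, the C4 gem-dimethyl effect and high dilution secure these. One operation thus turns an achiral chain into both rings, three stereocentres (C5, C6 and the quaternary C10) and a regiodefined C8=C9 enol silane.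

**Step 6**
Reactants: 9 enol silane ester; 10 1-bromobut-2-yne
Product: 13 methyl 8-oxo-14,15,17-trinorlabd-12-yne-6α-carboxylate (9β-but-2-ynyl chain; 9α-H), via tetrabutylammonium enolate 11 (not isolated), via 9-epi-ketone 12 (not isolated)
Conditions: Bu4NF (anhydrous, 4 Å MS), 10, THF, −78 °C to rt; then NaOMe (cat.), MeOH, rt
Reagents that add atoms: none
Why: Fluoride frees the C8–C9 enolate without loss of regiochemistry (regiospecific alkylation of a silyl enol ether), the slim and reactive propargylic bromide attacks the hindered C9 by SN2, and base equilibration turns any axial 9α-alkyl epimer into the equatorial 9β-alkyl ketone, which avoids the 1,3-diaxial contacts with H5 and H7.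

**Step 7**
Reactants: 13 methyl 8-oxo-14,15,17-trinorlabd-12-yne-6α-carboxylate
Product: 14 methyl 14,15-dinorlabd-8(17)-en-12-yne-6α-carboxylate
Conditions: Ph3PCH3Br, KOt-Bu, THF, 0 °C to reflux
Reagents that add atoms: methyltriphenylphosphonium bromide, C[P+](c1ccccc1)(c1ccccc1)c1ccccc1.[Br-]
Why: Wittig methylenation touches only the ketone (ester and alkyne are inert), and C9 is already at its thermodynamic configuration should the basic ylide enolise the ketone.

**Step 8**
Reactants: 14 methyl 14,15-dinorlabd-8(17)-en-12-yne-6α-carboxylate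
Product: 16 methyl 8α-hydroxy-14,15-dinorlabd-12-yne-6α-carboxylate, via tertiary hydroperoxide 15 (not isolated)
Conditions: Mn(dpm)3 (10 mol %), PhSiH3, O2 (1 atm), i-PrOH/CH2Cl2, 0 °C; then PPh3
Reagents that add atoms: dioxygen, O=O
Why: Mukaiyama hydration (metal hydride hydrogen atom transfer) is Markovnikov selective and much faster for the 1,1-disubstituted alkene than for the internal alkyne, and the tertiary C8 radical takes up O2 from the α face because the axial β approach is blocked by the syn-axial C10 methyl group, giving the equatorial 8α-oxygen and the axial 8β-methyl group.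

**Step 9**
Reactants: 16 methyl 8α-hydroxy-14,15-dinorlabd-12-yne-6α-carboxylate
Product: 17 8α-hydroxy-14,15-dinorlabd-12-yne-6α-carboxylic acid
Conditions: LiOH, THF/MeOH/H2O, 50 °C; then 1 M HCl
Reagents that add atoms: lithium hydroxide, [Li+].[OH-]
Why: Saponification of the equatorial methyl ester; the 6α-carboxyl group is the thermodynamic epimer and cannot lactonise onto the diequatorial tertiary 8α-hydroxyl of the rigid trans-decalin.

**Step 10**
Reactants: 17 8α-hydroxy-14,15-dinorlabd-12-yne-6α-carboxylic acid
Product: 20 14,15-dinorlabd-12-yne-6α,8α-diol, via thiohydroxamate ester 18 (not isolated), via C6 hydroperoxide 19 (not isolated)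
Conditions: 1-hydroxypyridine-2(1H)-thione, DCC, CH2Cl2, 0 °C, dark; then t-BuSH, O2, toluene, tungsten lamp, 0 °C; then P(OMe)3
Reagents that add atoms: dioxygen, O=O
Why: Barton decarboxylative hydroxylation: the thiohydroxamate ester fragments in a thiyl radical chain to CO2 and the secondary C6 radical, which takes up O2 from the α face because both axial methyl groups (C19 and C20) shield the β face, and phosphite reduction of the hydroperoxide keeps the new equatorial 6α C–O bond.

**Step 11**
Reactants: 20 14,15-dinorlabd-12-yne-6α,8α-diol; 21 vinyl bromide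
Product: 23 (12E)-labda-12,14-diene-6α,8α-diol, via alkenylzirconocene 22 (not isolated)
Conditions: Cp2Zr(H)Cl (3.5 equiv), THF, rt to 40 °C; then 21, Pd(PPh3)4 (5 mol %), ZnCl2 (20 mol %), THF, rt; aq NH4Cl
Reagents that add atoms: none
Why: Syn-hydrozirconation with excess reagent (two equivalents are taken up by the hydroxyl groups) equilibrates zirconium to the less hindered alkyne carbon C13, and the Negishi-type coupling with vinyl bromide proceeds with retention, so C11 and the new vinyl group end up trans (12E).

**Step 12**
Reactants: 23 (12E)-labda-12,14-diene-6α,8α-diol; 24 angelic acid ((2Z)-2-methylbut-2-enoic acid)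
Product: 26 (12E)-6α-angeloyloxylabda-12,14-dien-8α-ol (CNP0582767.1), via mixed anhydride 25 (not isolated)
Conditions: 24, 2,4,6-trichlorobenzoyl chloride, Et3N, toluene, rt; then 23, toluene, 80 °C
Reagents that add atoms: none
Why: Yamaguchi-type mixed anhydride esterification without a nucleophilic catalyst acylates only the secondary 6α-hydroxyl (the tertiary 8α-hydroxyl is inert) and is known to transfer the angeloyl group without Z to E isomerisation.

**Compound list**
1 | 2,2-dimethylpent-4-enal | C=CCC(C)(C)C=O | starting material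
2 | trimethyl phosphonoacetate | COC(=O)CP(=O)(OC)OC | starting material
3 | methyl (2E)-4,4-dimethylhepta-2,6-dienoate | C=CCC(C)(C)/C=C/C(=O)OC | intermediate
4 | pentane-2,4-dione | CC(=O)CC(C)=O | starting material
5 | (2E)-4-oxopent-2-en-2-yl trifluoromethanesulfonate | CC(=O)/C=C(\C)OS(=O)(=O)C(F)(F)F | intermediate
6 | methyl (2E)-7-(9-borabicyclo[3.3.1]nonan-9-yl)-4,4-dimethylhept-2-enoate | COC(=O)/C=C/C(C)(C)CCCB1C2CCCC1CCC2 | intermediate
7 | methyl (2E,8E)-4,4,8-trimethyl-10-oxoundeca-2,8-dienoate | COC(=O)/C=C/C(C)(C)CCC/C(C)=C/C(C)=O | intermediate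
8 | methyl (2E,8E)-4,4,8-trimethyl-10-(triisopropylsilyloxy)undeca-2,8,10-trienoate | COC(=O)/C=C/C(C)(C)CCC/C(C)=C/C(=C)O[Si](C(C)C)(C(C)C)C(C)C | intermediate
9 | trans-fused enol silane ester (5α-H, 10β-CH3, 6α-CO2Me, C8=C9 with 8-OSi(i-Pr)3) | C1[C@@]2(C)CCCC(C)(C)[C@@H]2[C@@H](C(=O)OC)CC(O[Si](C(C)C)(C(C)C)C(C)C)=1 | intermediate
10 | 1-bromobut-2-yne | CC#CCBr | starting material
11 | tetrabutylammonium C8–C9 enolate of the decalone ester | C1[C@@]2(C)CCCC(C)(C)[C@@H]2[C@@H](C(=O)OC)CC([O-])=1.CCCC[N+](CCCC)(CCCC)CCCC | intermediate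
12 | methyl 8-oxo-14,15,17-trinor-9-epi-labd-12-yne-6α-carboxylate (9α-alkyl, 9β-H) | CC#CC[C@H]1[C@@]2(C)CCCC(C)(C)[C@@H]2[C@@H](C(=O)OC)CC1=O | intermediate
13 | methyl 8-oxo-14,15,17-trinorlabd-12-yne-6α-carboxylate (9β-alkyl, 9α-H) | CC#CC[C@@H]1[C@@]2(C)CCCC(C)(C)[C@@H]2[C@@H](C(=O)OC)CC1=O | intermediate
14 | methyl 14,15-dinorlabd-8(17)-en-12-yne-6α-carboxylate | CC#CC[C@@H]1[C@@]2(C)CCCC(C)(C)[C@@H]2[C@@H](C(=O)OC)CC1=C | intermediate
15 | methyl 8α-hydroperoxy-14,15-dinorlabd-12-yne-6α-carboxylate | CC#CC[C@@H]1[C@@]2(C)CCCC(C)(C)[C@@H]2[C@@H](C(=O)OC)C[C@@]1(C)OO | intermediate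
16 | methyl 8α-hydroxy-14,15-dinorlabd-12-yne-6α-carboxylate | CC#CC[C@@H]1[C@@]2(C)CCCC(C)(C)[C@@H]2[C@@H](C(=O)OC)C[C@@]1(C)O | intermediate
17 | 8α-hydroxy-14,15-dinorlabd-12-yne-6α-carboxylic acid | CC#CC[C@@H]1[C@@]2(C)CCCC(C)(C)[C@@H]2[C@@H](C(=O)O)C[C@@]1(C)O | intermediate
18 | 2-thioxopyridin-1(2H)-yl 8α-hydroxy-14,15-dinorlabd-12-yne-6α-carboxylate | CC#CC[C@@H]1[C@@]2(C)CCCC(C)(C)[C@@H]2[C@@H](C(=O)On2ccccc2=S)C[C@@]1(C)O | intermediate
19 | 6α-hydroperoxy-14,15-dinorlabd-12-yn-8α-ol | CC#CC[C@@H]1[C@@]2(C)CCCC(C)(C)[C@@H]2[C@@H](OO)C[C@@]1(C)O | intermediate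
20 | 14,15-dinorlabd-12-yne-6α,8α-diol | CC#CC[C@@H]1[C@@]2(C)CCCC(C)(C)[C@@H]2[C@@H](O)C[C@@]1(C)O | intermediate
21 | vinyl bromide | C=CBr | starting material
22 | (12E)-13-chlorozirconocenyl alkene, both oxygens as chlorozirconocene alkoxides | Cl[Zr](C1C=CC=C1)(C1C=CC=C1)/C(C)=C/C[C@@H]1[C@@]2(C)CCCC(C)(C)[C@@H]2[C@@H](O[Zr](Cl)(C2C=CC=C2)C2C=CC=C2)C[C@@]1(C)O[Zr](Cl)(C1C=CC=C1)C1C=CC=C1 | intermediate
23 | (12E)-labda-12,14-diene-6α,8α-diol | C=C/C(C)=C/C[C@@H]1[C@@]2(C)CCCC(C)(C)[C@@H]2[C@@H](O)C[C@@]1(C)O | intermediate
24 | angelic acid | C/C=C(/C)C(=O)O | starting material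
25 | angelic 2,4,6-trichlorobenzoic anhydride | C/C=C(/C)C(=O)OC(=O)c1c(Cl)cc(Cl)cc1Cl | intermediate
26 | (12E)-6α-angeloyloxylabda-12,14-dien-8α-ol | C=C/C(C)=C/C[C@@H]1[C@@]2(C)CCCC(C)(C)[C@@H]2[C@@H](OC(=O)/C(C)=C\C)C[C@@]1(C)O | target

**Step count**
Total step count: 12. Longest linear sequence: 11 steps (1, 3–12).

**Steps most likely to fail**

Step 5 (key step). The hindered C5–C10 bond may form too slowly at the temperatures at which the catalyst discriminates. Silyl triflimide released by slow protodesilylation could then take over as an achiral catalyst and erode the enantiomeric purity, or the exo mode could leak to cis-fused material. The fallback replaces catalysis by a covalent auxiliary and a stoichiometric, chelating aluminium Lewis acid, and runs from 7 back to 9. Saponification of 7 (LiOH, THF/H2O) would give the keto dienoic acid F1. Pivaloyl chloride/Et3N would give the mixed pivalic anhydride F2, and (S)-4-benzyloxazolidin-2-one with LiCl/Et3N the N-enoyl imide F3. Soft enolisation (i-Pr3SiOTf, Et3N, CH2Cl2, −78 °C) would give the silyloxydiene imide F4. Me2AlCl (1.4 equiv, CH2Cl2, −30 °C) forms the cationic chelate of the s-cis imide, a much stronger activation. The benzyl group shields the face that leads to the wrong enantiomer, so the endo cycloaddition should give the adduct imide F5. MeOMgBr in MeOH/THF exchanges the auxiliary for methoxide and returns 9.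

Step 6. Proton transfer to the naked enolate, O-alkylation and slow SN2 attack at the neopentyl-type C9 may return unsubstituted ketone and scramble the enolate position.

Step 2. Geometric control may be lost in the O-triflation (partial reaction through a chelated or U-shaped enolate), or 5 may drift between E and Z under the basic coupling conditions. Either would put the chain on the inner position of the diene, and that isomer cannot reach the trans-fused transition state. The fallback takes the alkene geometry from a syn-hydrometalation instead of an enolate geometry, and runs from 3 (through its borane 6) back to 7. Commercial pent-3-yn-2-ol and Cp2Zr(H)Cl (2.2 equiv, THF) would give the alkoxide-bound alkenylzirconocene F6 with zirconium on the methyl-bearing carbon, and iodine would give the vinyl iodide (3E)-4-iodopent-3-en-2-ol F7. Coupling with 6 under the conditions of step 3 would give the allylic alcohol F8, and MnO2 (CH2Cl2) returns 7.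

**Further compounds**
F1 | step 5 | (2E,8E)-4,4,8-trimethyl-10-oxoundeca-2,8-dienoic acid | CC(=O)/C=C(\C)CCCC(C)(C)/C=C/C(=O)O
F2 | step 5 | (2E,8E)-4,4,8-trimethyl-10-oxoundeca-2,8-dienoic pivalic anhydride | CC(=O)/C=C(\C)CCCC(C)(C)/C=C/C(=O)OC(=O)C(C)(C)C
F3 | step 5 | (4S)-4-benzyl-3-[(2E,8E)-4,4,8-trimethyl-10-oxoundeca-2,8-dienoyl]-1,3-oxazolidin-2-one | CC(=O)/C=C(\C)CCCC(C)(C)/C=C/C(=O)N1[C@@H](Cc2ccccc2)COC1=O
F4 | step 5 | (4S)-4-benzyl-3-[(2E,8E)-4,4,8-trimethyl-10-(triisopropylsilyloxy)undeca-2,8,10-trienoyl]-1,3-oxazolidin-2-one | C=C(O[Si](C(C)C)(C(C)C)C(C)C)/C=C(\C)CCCC(C)(C)/C=C/C(=O)N1[C@@H](Cc2ccccc2)COC1=O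
F5 | step 5 | trans-fused enol silane with 6α-[(4S)-4-benzyl-2-oxo-1,3-oxazolidine-3-carbonyl] group (5α-H, 10β-CH3) | C1[C@@]2(C)CCCC(C)(C)[C@@H]2[C@@H](C(=O)N2[C@@H](Cc3ccccc3)COC2=O)CC(O[Si](C(C)C)(C(C)C)C(C)C)=1
F6 | step 2 | (3E)-4-chlorozirconocenylpent-3-en-2-yl chlorozirconocene alkoxide | Cl[Zr](C1C=CC=C1)(C1C=CC=C1)/C(C)=C/C(C)O[Zr](Cl)(C1C=CC=C1)C1C=CC=C1
F7 | step 2 | (3E)-4-iodopent-3-en-2-ol | I/C(C)=C/C(C)O
F8 | step 2 | methyl (2E,8E)-10-hydroxy-4,4,8-trimethylundeca-2,8-dienoate | COC(=O)/C=C/C(C)(C)CCC/C(C)=C/C(C)O
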